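The target is a mirror-symmetric chain of six rings; its central methylene carbon bridges the two inner butyrylphloroglucinol rings. Everything rests on disconnecting both aryl–CH2 bonds at this carbon. In one operation, two copies of a three-ring half (butyrylfilicinic acid–CH2–butyrylphloroglucinol–CH2–butyrylphloroglucinol, whose terminal ring carries the only free aromatic C–H) are joined by formaldehyde as a one-carbon linchpin: one half is hydroxymethylated and dehydrated to an ortho-quinone methide, and the free ring carbon of the second half adds to its methylene, forming the aryl–CH2 bond that unites the halves. The half is grown from commercial phlorobutyrophenone by one C-gem-dimethylation and two Mannich/quinone-methide chain extensions.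

Key step: step 4

Remark on the chemistry: the target has no stereocentre; every enolised β-triketone and phloroglucinol ring is drawn in the tautomeric form of the target formula, and other tautomers are taken as the same compound.

Step 1
Reactants: 1 phlorobutyrophenone; 2 iodomethane
Product: 3 butyrylfilicinic acid
Conditions: NaOMe (3 equiv), MeI (2.1 equiv), MeOH, 0 °C to rt; dilute HCl work-up
Reagents that add atoms: iodomethane, CI
Why: Dearomatising C-gem-dimethylation of the acylphloroglucinol polyanion (the classical conversion of an acylphloroglucinol into an acylfilicinic acid) should place both methyl groups on one ring carbon between two oxygens, because the mono-methylated carbon remains the most nucleophilic enolate site and the resulting β-triketone anion is too stabilised to take a third methyl readily.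

Step 2
Reactants: 3 butyrylfilicinic acid; 4 N,N-dimethylmethylideneammonium iodide; 1 phlorobutyrophenone (3 equiv)
Product: 7 butyrylfilicinic acid–CH2–butyrylphloroglucinol dimer (norflavaspidic acid BB), via Mannich base 5 (not isolated), via methylidene trione 6 (not isolated)
Conditions: (i) 4 (1.0 equiv), MeCN, 0 °C to rt; (ii) 1 (3 equiv), NaOAc (1.1 equiv), 60 °C; dilute HCl work-up, excess 1 recovered
Reagents that add atoms: N,N-dimethylmethylideneammonium iodide, C[N+](C)=C.[I-]
Why: Mannich aminomethylation of the only ring C–H of 3 should give betaine 5, which on warming loses dimethylamine to the ortho-quinone-methide-like 2-methylidene triketone 6; Michael-type (Friedel–Crafts) C-alkylation of the excess phloroglucinol 1 at C3 then gives 7, the excess of 1 suppressing a second alkylation.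

Step 3
Reactants: 7 norflavaspidic acid BB; 4 N,N-dimethylmethylideneammonium iodide; 1 phlorobutyrophenone (4 equiv)
Product: 10 three-ring half (butyrylfilicinic acid–CH2–butyrylphloroglucinol–CH2–butyrylphloroglucinol), via Mannich base 8 (not isolated), via quinone methide 9 (not isolated)
Conditions: (i) 4 (1.0 equiv), MeCN, rt; (ii) 1 (4 equiv), NaOAc (1.1 equiv), 70 °C; dilute HCl work-up, excess 1 recovered
Reagents that add atoms: N,N-dimethylmethylideneammonium iodide, C[N+](C)=C.[I-]
Why: The single free aromatic C–H of 7 should undergo the Mannich reaction to 8 (now without any free ring position, so it cannot self-condense), thermal loss of dimethylamine gives ortho-quinone methide 9, and Michael-type C-alkylation of excess 1 extends the chain by one ring while leaving one aromatic C–H on the new terminal ring.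

Step 4
Reactants: 10 three-ring half (2 equiv); 11 formaldehyde (1 equiv)
Product: 14 target hexamer CNP0237140.0, via hydroxymethyl trimer 12 (not isolated), via quinone methide 13 (not isolated)
Conditions: 37% aq. CH2O (0.5 equiv per 10), 1% aq. KOH, 0 °C, short contact time; then cold dilute HCl
Reagents that add atoms: formaldehyde, C=O
Why: In cold dilute alkali the terminal phloroglucinol ring of 10 is a phenolate whose single free carbon adds to formaldehyde (Lederer–Manasse hydroxymethylation) to give 12, which loses hydroxide by E1cB to the ortho-quinone methide 13. The same free ring carbon of a second molecule of 10 then adds to the exocyclic methylene of 13 (Michael-type, vinylogous Friedel–Crafts alkylation) and tautomerises back to the arene, so both aryl–CH2 bonds of the central bridge are made in one pot. The closest known reaction type is the formaldehyde condensation of acylphloroglucinols and acylfilicinic acids to methylene-bis compounds. No ring is closed and no stereocentre is formed, the product being achiral. The step needs site selectivity, and the substrate secures it: the filicinic ring has a quaternary C4 and a substituted C6 and the inner phloroglucinol ring is fully substituted, so the terminal-ring C–H is the only carbon nucleophile and nothing beyond the hexamer can form. Half an equivalent of formaldehyde, low temperature and prompt acidification should keep retro-Michael exchange of the existing methylene bridges from competing.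

Compound list
1 | 1-(2,4,6-trihydroxyphenyl)butan-1-one (phlorobutyrophenone) | CCCC(=O)c1c(O)cc(O)cc1O | starting material
2 | iodomethane | CI | starting material
3 | 2-butanoyl-3,5-dihydroxy-4,4-dimethylcyclohexa-2,5-dien-1-one (butyrylfilicinic acid) | CCCC(=O)C1=C(O)C(C)(C)C(O)=CC1=O | intermediate
4 | N,N-dimethylmethylideneammonium iodide (Eschenmoser's salt) | C[N+](C)=C.[I-] | starting material
5 | 2-butanoyl-6-[(dimethylamino)methyl]-3,5-dihydroxy-4,4-dimethylcyclohexa-2,5-dien-1-one | CCCC(=O)C1=C(O)C(C)(C)C(O)=C(CN(C)C)C1=O | intermediate
6 | 2-butanoyl-3-hydroxy-4,4-dimethyl-6-methylidenecyclohex-2-ene-1,5-dione | CCCC(=O)C1=C(O)C(C)(C)C(=O)C(=C)C1=O | intermediate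
7 | 2-butanoyl-6-[(3-butanoyl-2,4,6-trihydroxyphenyl)methyl]-3,5-dihydroxy-4,4-dimethylcyclohexa-2,5-dien-1-one (norflavaspidic acid BB) | CCCC(=O)C1=C(O)C(C)(C)C(O)=C(Cc2c(O)cc(O)c(C(=O)CCC)c2O)C1=O | intermediate
8 | 2-butanoyl-6-({3-butanoyl-5-[(dimethylamino)methyl]-2,4,6-trihydroxyphenyl}methyl)-3,5-dihydroxy-4,4-dimethylcyclohexa-2,5-dien-1-one | CCCC(=O)C1=C(O)C(C)(C)C(O)=C(Cc2c(O)c(CN(C)C)c(O)c(C(=O)CCC)c2O)C1=O | intermediate
9 | 2-butanoyl-4-[(5-butanoyl-2,4-dihydroxy-3,3-dimethyl-6-oxocyclohexa-1,4-dien-1-yl)methyl]-3,5-dihydroxy-6-methylidenecyclohexa-2,4-dien-1-one | C=C1C(=O)C(C(=O)CCC)=C(O)C(CC2=C(O)C(C)(C)C(O)=C(C(=O)CCC)C2=O)=C1O | intermediate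
10 | 2-butanoyl-6-({3-butanoyl-5-[(3-butanoyl-2,4,6-trihydroxyphenyl)methyl]-2,4,6-trihydroxyphenyl}methyl)-3,5-dihydroxy-4,4-dimethylcyclohexa-2,5-dien-1-one | CCCC(=O)C1=C(O)C(C)(C)C(O)=C(Cc2c(O)c(Cc3c(O)cc(O)c(C(=O)CCC)c3O)c(O)c(C(=O)CCC)c2O)C1=O | intermediate
11 | formaldehyde (37% aqueous solution) | C=O | starting material
12 | 2-butanoyl-6-[(3-butanoyl-5-{[3-butanoyl-2,4,6-trihydroxy-5-(hydroxymethyl)phenyl]methyl}-2,4,6-trihydroxyphenyl)methyl]-3,5-dihydroxy-4,4-dimethylcyclohexa-2,5-dien-1-one | CCCC(=O)C1=C(O)C(C)(C)C(O)=C(Cc2c(O)c(Cc3c(O)c(CO)c(O)c(C(=O)CCC)c3O)c(O)c(C(=O)CCC)c2O)C1=O | intermediate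
13 | 2-butanoyl-4-({3-butanoyl-5-[(5-butanoyl-2,4-dihydroxy-3,3-dimethyl-6-oxocyclohexa-1,4-dien-1-yl)methyl]-2,4,6-trihydroxyphenyl}methyl)-3,5-dihydroxy-6-methylidenecyclohexa-2,4-dien-1-one | C=C1C(=O)C(C(=O)CCC)=C(O)C(Cc2c(O)c(CC3=C(O)C(C)(C)C(O)=C(C(=O)CCC)C3=O)c(O)c(C(=O)CCC)c2O)=C1O | intermediate
14 | CNP0237140.0: bis{3-butanoyl-5-[(3-butanoyl-5-{(5-butanoyl-2,4-dihydroxy-3,3-dimethyl-6-oxocyclohexa-1,4-dien-1-yl)methyl}-2,4,6-trihydroxyphenyl)methyl]-2,4,6-trihydroxyphenyl}methane | CCCC(=O)C1=C(O)C(C)(C)C(O)=C(Cc2c(O)c(Cc3c(O)c(Cc4c(O)c(Cc5c(O)c(CC6=C(O)C(C)(C)C(O)=C(C(=O)CCC)C6=O)c(O)c(C(=O)CCC)c5O)c(O)c(C(=O)CCC)c4O)c(O)c(C(=O)CCC)c3O)c(O)c(C(=O)CCC)c2O)C1=O | target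

Total step count: 4
Longest linear sequence: 4 steps (1 → 3 → 7 → 10 → 14)

Steps most likely to fail

Step 4. In alkali the existing methylene bridges may exchange by retro-Michael cleavage and re-addition (rottlerone-type scrambling of ring units), or the hydroxymethylation may stall with the substoichiometric formaldehyde. The fallback sets out from 10 and replaces the three-component alkaline condensation by a stepwise, non-alkaline two-component coupling. One portion of 10 would be aminomethylated at its free ring carbon with N,N-dimethylmethylideneammonium iodide (MeCN, rt) and the dimethylaminomethyl trimer F1 isolated. F1 would then be heated with a second portion of 10 and NaOAc in MeCN (60–70 °C), so that quinone methide 13 is generated by loss of dimethylamine and trapped by 10. The fallback comes back to the route at 14.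

Step 3. On heating Mannich base 8, expulsion of the stabilised filicinic acid enolate may compete with loss of dimethylamine and cleave the bridge already made, and the new product may be alkylated a second time. The fallback sets out from 1 and builds the two phloroglucinol rings first. Condensation of excess 1 with aqueous formaldehyde (1% aq. KOH, 0 °C) would give the symmetric bis(3-butanoyl-2,4,6-trihydroxyphenyl)methane F2. One of its two equivalent free ring carbons would then be capped with methylidene trione 6, generated from 3 through Mannich base 5 exactly as in step 2 (F2 in excess, NaOAc, MeCN, 60 °C). The only quinone-methide precursor is then 5, which has no bridge to lose. The fallback comes back to the route at 10.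

Step 1. Under- and over-methylation at carbon and competing O-methylation may give a mixture that is hard to separate. The fallback sets out from 1 and blocks the second ring position before the methylation. Friedel–Crafts butanoylation (butanoyl chloride, AlCl3, PhNO2/CH2Cl2) would give 2,4-dibutanoylphloroglucinol F3, whose single free ring carbon must take both methyl groups (MeI, NaOMe, MeOH) to give 2,6-dibutanoyl-3,5-dihydroxy-4,4-dimethylcyclohexa-2,5-dien-1-one F4. One of its two equivalent butanoyl groups would then be removed by controlled acid-mediated retro-Friedel–Crafts deacylation (about 80% H2SO4, gentle warming, monitored). The fallback comes back to the route at 3.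

Further compounds
F1 | step 4 | 2-butanoyl-6-[(3-butanoyl-5-{[3-butanoyl-5-[(dimethylamino)methyl]-2,4,6-trihydroxyphenyl]methyl}-2,4,6-trihydroxyphenyl)methyl]-3,5-dihydroxy-4,4-dimethylcyclohexa-2,5-dien-1-one | CCCC(=O)C1=C(O)C(C)(C)C(O)=C(Cc2c(O)c(Cc3c(O)c(CN(C)C)c(O)c(C(=O)CCC)c3O)c(O)c(C(=O)CCC)c2O)C1=O
F2 | step 3 | bis(3-butanoyl-2,4,6-trihydroxyphenyl)methane | CCCC(=O)c1c(O)cc(O)c(Cc2c(O)cc(O)c(C(=O)CCC)c2O)c1O
F3 | step 1 | 1,1'-(2,4,6-trihydroxy-1,3-phenylene)di(butan-1-one) (2,4-dibutanoylphloroglucinol) | CCCC(=O)c1c(O)cc(O)c(C(=O)CCC)c1O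
F4 | step 1 | 2,6-dibutanoyl-3,5-dihydroxy-4,4-dimethylcyclohexa-2,5-dien-1-one | CCCC(=O)C1=C(O)C(C)(C)C(O)=C(C(=O)CCC)C1=O
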